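**Retrosynthetic overview**
- The target (13) is epiafzelechin-(4β→8)-ent-epiafzelechin-(4α→8)-epiafzelechin; it comes from its nona-O-benzyl ether 12 by hydrogenolysis.
- Upper bond C4(top)–C8(middle): anodic C4–H/C8–H cross-coupling of tri-O-benzyl-epiafzelechin 3 (as a pooled C4 cation) with dimer 9.
- Lower bond C4(middle)–C8(bottom): the same anodic coupling of tri-O-benzyl-ent-epiafzelechin 6 with 3.
- 3 comes from (−)-epiafzelechin 1; 6 comes from (+)-afzelechin 4 by C2 epimerisation to ent-epiafzelechin 5, then benzylation.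
- No ring is built: the three pyran rings and the six C2/C3 centres are bought, and each C4 centre is set by its own 2,3-cis unit (3,4-trans attack).

Assumption: (−)-epiafzelechin, (+)-afzelechin and S,S-diphenyl-N-tosylsulfilimine (Ph2S=NTs, Cc1ccc(cc1)S(=O)(=O)N=S(c1ccccc1)c1ccccc1, recovered unchanged) are taken as catalogue items, and in each electrolysis the proton released in the anolyte balances the proton reduced at the cathode, so the net equation is C4–H + C8–H → C4–C8 + H2.

**Route**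

Step 1
Reactants: 1 (−)-epiafzelechin; 2 benzyl bromide
Product: 3 5,7,4′-tri-O-benzyl-(−)-epiafzelechin
Conditions: BnBr (3.3 equiv), K2CO3 (3.5 equiv), DMF, 0 °C → rt, 16 h
Reagents that add atoms: benzyl bromide (2), BrCc1ccccc1
Why: Williamson ether synthesis in which K2CO3 deprotonates only the three phenols, so the secondary C3 alcohol stays free and the bought (2R,3R) centres are untouched.

Step 2
Reactants: 4 (+)-afzelechin
Product: 5 (+)-epiafzelechin (ent-epiafzelechin; 2S,3S)
Conditions: degassed 0.1 M KH2PO4/K2HPO4 buffer (pH 8), 100 °C, sealed tube, Ar, 1 h; reversed-phase HPLC, recovered 4 recycled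
Reagents that add atoms: none
Why: Base-induced C2 epimerisation (retro-oxa-Michael/oxa-Michael) in which the 4′-phenoxide opens the O1–C2 bond to a para-quinone methide that recloses on either face while C3 stays S, giving an equilibrium mixture of roughly one part 2,3-cis 5 to three parts 4 (estimated from the catechin series).

Step 3
Reactants: 5 (+)-epiafzelechin; 2 benzyl bromide
Product: 6 5,7,4′-tri-O-benzyl-ent-epiafzelechin
Conditions: BnBr (3.3 equiv), K2CO3 (3.5 equiv), DMF, 0 °C → rt, 16 h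
Reagents that add atoms: benzyl bromide (2), BrCc1ccccc1
Why: Williamson ether synthesis as in step 1, which also locks C2 because the 4′-phenol needed for ring opening is capped.

Step 4
Reactants: 6 5,7,4′-tri-O-benzyl-ent-epiafzelechin; 3 5,7,4′-tri-O-benzyl-(−)-epiafzelechin
Product: 9 hexa-O-benzyl dimer ent-epiafzelechin-(4α→8)-epiafzelechin (each unit 5,7,4′-tri-O-benzyl), via tribenzyl-ent-epiafzelechin C4 cation 7 (not isolated), via tribenzyl-ent-epiafzelechin C4 aminosulfonium ion 8 (not isolated)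
Conditions: 6, Ph2S=NTs (3 equiv), 0.1 M Bu4NB(C6F5)4, CH2Cl2, divided cell (carbon-felt anode; Pt cathode, TfOH catholyte), 8 mA, 2.2 F/mol, −78 °C; then 3 (3 equiv), −78 → −20 °C, 2 h
Reagents that add atoms: none
Why: Proposed new method: anodic C4–H/C8–H cross-coupling of flavans by a stabilised cation pool, in which ring A of 6 (a 1,3,5-trioxygenated arene, estimated to oxidise near +1.3 V vs SCE, below ring B, the benzyl groups and the sulfilimine) gives a radical cation that loses the benzylic C4 proton and a second electron to form the 2,4,6-trioxygenated benzylic cation 7, which the weakly nucleophilic Ph2S=NTs caps reversibly as 8 (and buffers the released proton) so that it is neither over-oxidised nor consumed by C8 of unreacted 6; with the current off 8 re-ionises (SN1) and C8 of 3 adds in a Friedel–Crafts step to the face opposite the C3 hydroxyl and C2 aryl groups of the 2,3-cis unit, setting the new C4 centre 3,4-trans (4α) under control of the bought centres; the closest known reaction type is the stabilised cation-pool benzylic C–H/aromatic C–H cross-coupling of toluenes through benzylaminosulfonium ions, here extended to the secondary C4–H of a flavan-3-ol, whose chemical counterpart is DDQ oxidation followed by Lewis-acid Friedel–Crafts coupling.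

Step 5
Reactants: 3 5,7,4′-tri-O-benzyl-(−)-epiafzelechin; 9 hexa-O-benzyl dimer
Product: 12 nona-O-benzyl trimer epiafzelechin-(4β→8)-ent-epiafzelechin-(4α→8)-epiafzelechin, via tribenzyl-epiafzelechin C4 cation 10 (not isolated), via tribenzyl-epiafzelechin C4 aminosulfonium ion 11 (not isolated)
Conditions: 3, Ph2S=NTs (3 equiv), 0.1 M Bu4NB(C6F5)4, CH2Cl2, divided cell (carbon-felt anode; Pt cathode, TfOH catholyte), 8 mA, 2.2 F/mol, −78 °C; then 9 (1.5 equiv), −78 → −20 °C, 3 h; excess 9 recovered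
Reagents that add atoms: none
Why: Proposed new method: the same anodic stabilised-cation-pool C4–H activation, now on 3, where cation 10 is stored as 11 and then released to the most nucleophilic and least hindered site of 9, C8 of its upper unit (the regiochemistry seen in Lewis-acid couplings of benzylated dimers), again anti to the C3 hydroxyl and C2 aryl groups of the 2,3-cis electrophile, which sets the 3,4-trans (4β) centre; the closest known reaction type is, as in step 4, benzylic C–H/aromatic C–H cross-coupling through benzylaminosulfonium ions.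

Step 6
Reactants: 12 nona-O-benzyl trimer
Product: 13 epiafzelechin-(4β→8)-ent-epiafzelechin-(4α→8)-epiafzelechin (CNP0191553.2)
Conditions: H2 (1 atm), 20% Pd(OH)2/C, THF/MeOH/H2O (20:1:1), rt, 12 h; Sephadex LH-20, lyophilise
Reagents that add atoms: none
Why: Catalytic hydrogenolysis of the nine benzyl aryl ethers, which in benzylated proanthocyanidins leaves the interflavan bonds, the pyran rings and all eight stereocentres intact.

**Compound list**
1 | (−)-epiafzelechin, (2R,3R)-2-(4-hydroxyphenyl)chromane-3,5,7-triol (2,3-cis) | Oc1cc(O)c2c(c1)O[C@H](c1ccc(O)cc1)[C@H](O)C2 | starting material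
2 | benzyl bromide | BrCc1ccccc1 | starting material
3 | 5,7,4′-tri-O-benzyl-(−)-epiafzelechin, (2R,3R)-5,7-bis(benzyloxy)-2-[4-(benzyloxy)phenyl]chroman-3-ol | C(c1ccccc1)Oc1cc(OCc3ccccc3)c2c(c1)O[C@H](c1ccc(OCc3ccccc3)cc1)[C@H](O)C2 | intermediate
4 | (+)-afzelechin, (2R,3S)-2-(4-hydroxyphenyl)chromane-3,5,7-triol (2,3-trans) | Oc1cc(O)c2c(c1)O[C@H](c1ccc(O)cc1)[C@@H](O)C2 | starting material
5 | (+)-epiafzelechin (ent-epiafzelechin), (2S,3S)-2-(4-hydroxyphenyl)chromane-3,5,7-triol (2,3-cis) | Oc1cc(O)c2c(c1)O[C@@H](c1ccc(O)cc1)[C@@H](O)C2 | intermediate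
6 | 5,7,4′-tri-O-benzyl-ent-epiafzelechin, (2S,3S)-5,7-bis(benzyloxy)-2-[4-(benzyloxy)phenyl]chroman-3-ol | C(c1ccccc1)Oc1cc(OCc3ccccc3)c2c(c1)O[C@@H](c1ccc(OCc3ccccc3)cc1)[C@@H](O)C2 | intermediate
7 | C4 benzylic cation of 6, (2S,3S)-configured (cation shown; counter-ion B(C6F5)4−) | C(c1ccccc1)Oc1cc(OCc3ccccc3)c2c(c1)O[C@@H](c1ccc(OCc3ccccc3)cc1)[C@@H](O)[CH+]2 | intermediate
8 | 3,4-trans (4α) N-tosyl-S,S-diphenylaminosulfonium ion at C4 of 6 (cation shown; counter-ion B(C6F5)4−) | C(c1ccccc1)Oc1cc(OCc3ccccc3)c2c(c1)O[C@@H](c1ccc(OCc3ccccc3)cc1)[C@@H](O)[C@@H]2N([S+](c1ccccc1)c1ccccc1)S(=O)(=O)c1ccc(C)cc1 | intermediate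
9 | hexa-O-benzyl dimer, 5,7,4′-tri-O-benzyl-ent-epiafzelechin-(4α→8)-5,7,4′-tri-O-benzyl-epiafzelechin; upper unit (2S,3S) 2,3-cis-3,4-trans, lower unit (2R,3R) | C(c1ccccc1)Oc1cc(OCc3ccccc3)c2c(c1)O[C@@H](c1ccc(OCc3ccccc3)cc1)[C@@H](O)[C@@H]2c1c(OCc3ccccc3)cc(OCc3ccccc3)c2c1O[C@H](c1ccc(OCc3ccccc3)cc1)[C@H](O)C2 | intermediate
10 | C4 benzylic cation of 3, (2R,3R)-configured (cation shown; counter-ion B(C6F5)4−) | C(c1ccccc1)Oc1cc(OCc3ccccc3)c2c(c1)O[C@H](c1ccc(OCc3ccccc3)cc1)[C@H](O)[CH+]2 | intermediate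
11 | 3,4-trans (4β) N-tosyl-S,S-diphenylaminosulfonium ion at C4 of 3 (cation shown; counter-ion B(C6F5)4−) | C(c1ccccc1)Oc1cc(OCc3ccccc3)c2c(c1)O[C@H](c1ccc(OCc3ccccc3)cc1)[C@H](O)[C@H]2N([S+](c1ccccc1)c1ccccc1)S(=O)(=O)c1ccc(C)cc1 | intermediate
12 | nona-O-benzyl trimer, tri-O-benzyl-epiafzelechin-(4β→8)-tri-O-benzyl-ent-epiafzelechin-(4α→8)-tri-O-benzyl-epiafzelechin; units (2R,3R), (2S,3S), (2R,3R), both interflavan bonds 3,4-trans | C(c1ccccc1)Oc1ccc([C@H]2Oc3cc(OCc5ccccc5)cc(OCc5ccccc5)c3[C@H](c3c(OCc5ccccc5)cc(OCc5ccccc5)c4c3O[C@@H](c3ccc(OCc5ccccc5)cc3)[C@@H](O)[C@@H]4c3c(OCc5ccccc5)cc(OCc5ccccc5)c4c3O[C@H](c3ccc(OCc5ccccc5)cc3)[C@H](O)C4)[C@H]2O)cc1 | intermediate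
13 | epiafzelechin-(4β→8)-ent-epiafzelechin-(4α→8)-epiafzelechin (CNP0191553.2); top unit (2R,3R) 3,4-trans, middle unit (2S,3S) 3,4-trans, bottom unit (2R,3R) | Oc1ccc([C@H]2Oc3cc(O)cc(O)c3[C@H](c3c(O)cc(O)c4c3O[C@@H](c3ccc(O)cc3)[C@@H](O)[C@@H]4c3c(O)cc(O)c4c3O[C@H](c3ccc(O)cc3)[C@H](O)C4)[C@H]2O)cc1 | target

**Step count**
Total steps: 6. Longest linear sequence: 5 steps (4 → 5 → 6 → 9 → 12 → 13).

**Steps most likely to fail, with fallbacks**

Step 4 (new anodic coupling; risks are ring amination, self-coupling of 6 and acid damage). The fallback sets out from 6 and uses the known two-stage chemical route. DDQ (2 equiv) and 2-ethoxyethanol in CH2Cl2 at rt give 4α-(2-ethoxyethoxy)-5,7,4′-tri-O-benzyl-ent-epiafzelechin F1. F1 and 3 (4 equiv) with catalytic TMSOTf in CH2Cl2 at −78 °C then give 9, where the route is rejoined.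

Step 5 (the same new coupling on a dimeric nucleophile; added risks are attack at C6 and over-coupling to a tetramer). The fallback sets out from 3. DDQ and 2-ethoxyethanol in CH2Cl2 give 4β-(2-ethoxyethoxy)-5,7,4′-tri-O-benzyl-epiafzelechin F2. F2 and 9 (1.5 equiv) with catalytic TMSOTf in CH2Cl2 at −78 °C give 12, where the route is rejoined.

Step 2 (the wanted 2,3-cis isomer is the minor partner of the equilibrium). The fallback sets out from 1 and turns the same equilibrium to advantage. Buffer epimerisation of 1 gives mainly the 2,3-trans isomer (−)-afzelechin F3 (2S,3R). Benzylation (BnBr, K2CO3, DMF) gives 5,7,4′-tri-O-benzyl-(−)-afzelechin F4. Dess–Martin periodinane in CH2Cl2 gives (2S)-5,7-bis(benzyloxy)-2-[4-(benzyloxy)phenyl]chroman-3-one F5. LiBH(s-Bu)3 (L-Selectride) in THF at −78 °C adds hydride anti to the C2 aryl group and gives the 2,3-cis alcohol 6, where the route is rejoined; steps 2 and 3 and compounds 4 and 5 are then not needed.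

**Further compounds**
F1 | step 4 | 4α-(2-ethoxyethoxy)-5,7,4′-tri-O-benzyl-ent-epiafzelechin (3,4-trans) | C(c1ccccc1)Oc1cc(OCc3ccccc3)c2c(c1)O[C@@H](c1ccc(OCc3ccccc3)cc1)[C@@H](O)[C@@H]2OCCOCC
F2 | step 5 | 4β-(2-ethoxyethoxy)-5,7,4′-tri-O-benzyl-epiafzelechin (3,4-trans) | C(c1ccccc1)Oc1cc(OCc3ccccc3)c2c(c1)O[C@H](c1ccc(OCc3ccccc3)cc1)[C@H](O)[C@H]2OCCOCC
F3 | step 2 | (−)-afzelechin, (2S,3R)-2-(4-hydroxyphenyl)chromane-3,5,7-triol | Oc1cc(O)c2c(c1)O[C@@H](c1ccc(O)cc1)[C@H](O)C2
F4 | step 2 | 5,7,4′-tri-O-benzyl-(−)-afzelechin (2S,3R) | C(c1ccccc1)Oc1cc(OCc3ccccc3)c2c(c1)O[C@@H](c1ccc(OCc3ccccc3)cc1)[C@H](O)C2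
F5 | step 2 | (2S)-5,7-bis(benzyloxy)-2-[4-(benzyloxy)phenyl]chroman-3-one | C(c1ccccc1)Oc1cc(OCc3ccccc3)c2c(c1)O[C@@H](c1ccc(OCc3ccccc3)cc1)C(=O)C2
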